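The target hides a twofold-symmetric core: the two identical 3,4,5-trimethoxyphenyl groups cap ring carbon C2 of the oxolane and the exocyclic carbonyl C7', the ends of the chain C2–C3–C4–C7', whose branches C9 and ring carbon C5 are both hydroxymethyl-level carbons. Disconnecting both aryl–carbon bonds at once leads to the enantiopure cis-fused bislactone 8, the double lactone of (2S,3S)-2,3-bis(hydroxymethyl)succinic acid, made by twofold auxiliary-controlled alkylation. In one operation two aryllithium molecules add once to each lactone carbonyl and deliver the whole skeleton as diketone diol 12. Mono-reduction of one homotopic end closes the cis-2-aryl oxolane, and epimerisation at C4 finishes the synthesis.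

Key step: step 6

Remark: the oxolane is numbered O1, C2 (aryl), C3 (CH2OH, C9), C4 (aroyl, C7'), C5, so the target is (2S,3S,4R) with the aryl cis and the aroyl trans to C9; 12 and 13 are drawn as open keto alcohols and are assumed to equilibrate freely with their hemiketal ring forms.

Step 1
Reactants: 1 succinyl chloride; 2 (R)-4-benzyl-2-oxazolidinone (2 equiv)
Product: 3 1,4-bis[(4R)-4-benzyl-2-oxo-1,3-oxazolidin-3-yl]butane-1,4-dione
Conditions: 2, n-BuLi (1.0 equiv per 2), THF, −78 °C; then 1 (0.5 equiv), −78 to 0 °C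
Reagents that add atoms: none
Why: Twofold N-acylation of the lithiated oxazolidinone by the diacid chloride, a standard imide formation that touches no stereocentre.

Step 2
Reactants: 3 1,4-bis[(4R)-4-benzyl-2-oxo-1,3-oxazolidin-3-yl]butane-1,4-dione; 4 benzyl chloromethyl ether
Product: 5 (2S)-2-[(benzyloxy)methyl]-1,4-bis[(4R)-4-benzyl-2-oxo-1,3-oxazolidin-3-yl]butane-1,4-dione
Conditions: TiCl4 (1.05 equiv), iPr2NEt (1.1 equiv), CH2Cl2, 0 °C; then 4 (1.5 equiv), 0 °C
Reagents that add atoms: none
Why: Evans alkylation of a chlorotitanium enolate: TiCl4 and the amine give the chelated Z-enolate of one imide, the oxocarbenium-like electrophile from 4 enters on the face away from the auxiliary benzyl group, which with the (R)-auxiliary sets the new centre as S, and TiCl4 is returned when chloride leaves 4; recovered 3 and any 6 formed by alkylation at both ends both remain useful.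

Step 3
Reactants: 5 (2S)-2-[(benzyloxy)methyl]-1,4-bis[(4R)-4-benzyl-2-oxo-1,3-oxazolidin-3-yl]butane-1,4-dione; 4 benzyl chloromethyl ether
Product: 6 (2S,3S)-2,3-bis[(benzyloxy)methyl]-1,4-bis[(4R)-4-benzyl-2-oxo-1,3-oxazolidin-3-yl]butane-1,4-dione
Conditions: TiCl4 (1.1 equiv), iPr2NEt (1.2 equiv), CH2Cl2, 0 °C; then 4 (2 equiv), 0 °C to rt
Reagents that add atoms: none
Why: Second Evans titanium-enolate alkylation: only the remaining methylene is enolised, since the methine already substituted is held out of alignment by allylic 1,3-strain in its imide, and its own (R)-auxiliary again steers the electrophile to the face that gives S, so the twofold-symmetric (2S,3S) array results under reagent control.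

Step 4
Reactants: 6 (2S,3S)-2,3-bis[(benzyloxy)methyl]-1,4-bis[(4R)-4-benzyl-2-oxo-1,3-oxazolidin-3-yl]butane-1,4-dione
Product: 8 (1S,5S)-3,7-dioxabicyclo[3.3.0]octane-2,6-dione (cis-fused bislactone), via diol bis-imide 7 (not isolated)
Conditions: H2 (1 atm), 10% Pd/C, EtOAc, rt; filter; then p-TsOH (cat.), CH2Cl2, rt
Reagents that add atoms: none
Why: Hydrogenolysis of both benzyl ethers over Pd/C followed by twofold acid-catalysed lactonisation (5-exo-trig acyl substitution), in which each primary alcohol attacks the imide carbonyl on the neighbouring carbon and expels the oxazolidinone; no stereocentre is touched and the (2S,3S) array can close only to the cis-fused bicycle.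

Step 5
Reactants: 9 5-bromo-1,2,3-trimethoxybenzene
Product: 10 3,4,5-trimethoxyphenyllithium (THF solution, used at once)
Conditions: n-BuLi (1.0 equiv), THF, −78 °C, 30 min
Reagents that add atoms: n-butyllithium, [Li]CCCC
Why: Bromine–lithium exchange, fast and clean at −78 °C for this aryl bromide, with the butyl bromide formed being inert towards the aryllithium at that temperature.

Step 6
Reactants: 8 (1S,5S)-3,7-dioxabicyclo[3.3.0]octane-2,6-dione; 10 3,4,5-trimethoxyphenyllithium (2.1 equiv)
Product: 12 (2S,3S)-2,3-bis(hydroxymethyl)-1,4-bis(3,4,5-trimethoxyphenyl)butane-1,4-dione, via dilithium bis-hemiketal dialkoxide 11 (not isolated)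
Conditions: 10 added by cannula to 8, THF, −78 °C; AcOH (2.2 equiv) in THF at −78 °C, then aq. NaHCO3
Reagents that add atoms: none
Why: Each aryllithium adds to one lactone carbonyl (nucleophilic acyl addition) and the five-membered lithium hemiketal alkoxide so formed does not collapse to the ketone at −78 °C, so no carbonyl is offered twice and the second equivalent is taken up by the second, symmetry-equivalent lactone. The closest known reaction type is the single addition of aryllithiums to γ-lactones and sugar lactones that precedes silane reduction in C-aryl glycoside and furofuran lignan work. No ring is closed in the bond-forming event; the hemiketal forms that 12 adopts afterwards are only ring–chain tautomers. No stereocentre is created: C3 and C4 come unchanged from 8, and the anomeric centres of the hemiketal forms are labile and are erased later. The selectivity needed is one aryl group per carbonyl and addition in preference to α-deprotonation; the stability of the tetrahedral alkoxides secures the first, and the second is served by the low temperature and by the fact that a cis-fused bislactone cannot be epimerised at one centre without forming a strained trans-fused bicycle. Quenching with acetic acid at −78 °C keeps the open keto tautomer from epimerising next to its carbonyl groups.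

Step 7
Reactants: 12 (2S,3S)-2,3-bis(hydroxymethyl)-1,4-bis(3,4,5-trimethoxyphenyl)butane-1,4-dione
Product: 13 (3,4,5-trimethoxyphenyl)[(2S,3S,4S)-3-(hydroxymethyl)-2-(3,4,5-trimethoxyphenyl)oxolan-4-yl]methanone (all-cis)
Conditions: Et3SiH (1.0 equiv), BF3·OEt2 (1.2 equiv), CH2Cl2, −78 °C; Et3N then aq. NaHCO3 at −78 °C
Reagents that add atoms: none
Why: Ionic hydrogenation (silane reduction of an aryl hemiketal through its oxocarbenium ion): BF3·OEt2 ionises one of the two homotopic hemiketals and is released again after hydride transfer, Et3SiH attacks the 2-aryl oxocarbenium ion on the convex face of the cis-fused bicycle, anti to the C3 and C4 branches, so the aryl group ends endo and cis to C9 (C2 = S), while the limiting amount of silane leaves the second hemiketal, and recovered 12 is recycled.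

Step 8
Reactants: 13 (3,4,5-trimethoxyphenyl)[(2S,3S,4S)-3-(hydroxymethyl)-2-(3,4,5-trimethoxyphenyl)oxolan-4-yl]methanone
Product: 14 (3,4,5-trimethoxyphenyl)[(2S,3S,4R)-3-(hydroxymethyl)-2-(3,4,5-trimethoxyphenyl)oxolan-4-yl]methanone (target)
Conditions: DBU (0.5 equiv), CH2Cl2, rt
Reagents that add atoms: none
Why: Base-mediated epimerisation through the enolate of the aryl ketone (thermodynamic equilibration): C4 is the only centre α to a carbonyl, the crowded all-cis isomer relaxes to the 3,4-trans ketone (C4 becomes R), and because the trans ketone cannot reach the C9 hydroxyl to form a hemiketal the open target accumulates, with C2 and C3 untouched.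

Compound list
1 | succinyl chloride | O=C(Cl)CCC(=O)Cl | starting material
2 | (R)-4-benzyl-2-oxazolidinone | O=C1N[C@H](Cc2ccccc2)CO1 | starting material
3 | 1,4-bis[(4R)-4-benzyl-2-oxo-1,3-oxazolidin-3-yl]butane-1,4-dione | O=C(CCC(=O)N1[C@H](Cc2ccccc2)COC1=O)N1[C@H](Cc2ccccc2)COC1=O | intermediate
4 | benzyl chloromethyl ether | ClCOCc1ccccc1 | starting material
5 | (2S)-2-[(benzyloxy)methyl]-1,4-bis[(4R)-4-benzyl-2-oxo-1,3-oxazolidin-3-yl]butane-1,4-dione | O=C(N1[C@H](Cc2ccccc2)COC1=O)[C@H](COCc1ccccc1)CC(=O)N1[C@H](Cc2ccccc2)COC1=O | intermediate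
6 | (2S,3S)-2,3-bis[(benzyloxy)methyl]-1,4-bis[(4R)-4-benzyl-2-oxo-1,3-oxazolidin-3-yl]butane-1,4-dione | O=C(N1[C@H](Cc2ccccc2)COC1=O)[C@H](COCc1ccccc1)[C@@H](COCc1ccccc1)C(=O)N1[C@H](Cc2ccccc2)COC1=O | intermediate
7 | (2S,3S)-2,3-bis(hydroxymethyl)-1,4-bis[(4R)-4-benzyl-2-oxo-1,3-oxazolidin-3-yl]butane-1,4-dione (diol bis-imide, not isolated) | O=C(N1[C@H](Cc2ccccc2)COC1=O)[C@H](CO)[C@@H](CO)C(=O)N1[C@H](Cc2ccccc2)COC1=O | intermediate
8 | (1S,5S)-3,7-dioxabicyclo[3.3.0]octane-2,6-dione, cis-fused | O=C1OC[C@@H]2[C@H]1COC2=O | intermediate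
9 | 5-bromo-1,2,3-trimethoxybenzene | COc1cc(Br)cc(OC)c1OC | starting material
10 | 3,4,5-trimethoxyphenyllithium | [Li]c1cc(OC)c(OC)c(OC)c1 | intermediate
11 | dilithium (1S,5S)-2,6-bis(3,4,5-trimethoxyphenyl)-3,7-dioxabicyclo[3.3.0]octane-2,6-diolate (anomeric centres undefined, not isolated) | [Li]OC1(c2cc(OC)c(OC)c(OC)c2)OC[C@@H]2[C@H]1COC2(O[Li])c1cc(OC)c(OC)c(OC)c1 | intermediate
12 | (2S,3S)-2,3-bis(hydroxymethyl)-1,4-bis(3,4,5-trimethoxyphenyl)butane-1,4-dione (open tautomer of the bis-hemiketal) | O=C(c1cc(OC)c(OC)c(OC)c1)[C@H](CO)[C@@H](CO)C(=O)c1cc(OC)c(OC)c(OC)c1 | intermediate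
13 | (3,4,5-trimethoxyphenyl)[(2S,3S,4S)-3-(hydroxymethyl)-2-(3,4,5-trimethoxyphenyl)oxolan-4-yl]methanone, all-cis | COc1cc(C(=O)[C@@H]2CO[C@H](c3cc(OC)c(OC)c(OC)c3)[C@@H]2CO)cc(OC)c1OC | intermediate
14 | (3,4,5-trimethoxyphenyl)[(2S,3S,4R)-3-(hydroxymethyl)-2-(3,4,5-trimethoxyphenyl)oxolan-4-yl]methanone | COc1cc(C(=O)[C@H]2CO[C@H](c3cc(OC)c(OC)c(OC)c3)[C@@H]2CO)cc(OC)c1OC | target

Total step count: 8. Longest linear sequence: 7 steps (steps 1–4 and 6–8); step 5 is a one-step branch.

Steps most likely to fail

Step 7. What may go wrong: hydride transfer to both homotopic hemiketals instead of one, and acid-promoted cyclodehydration of the 1,4-dicarbonyl array (Paal–Knorr pathway) before hydride arrives. The fallback sets out from 8 and comes back at 13; it brings in the aryl groups one after the other, so that only one hemiketal is ever present. One equivalent of 10 is added to an excess of 8 (THF, −78 °C, AcOH quench) to give (1S,5S)-6-hydroxy-6-(3,4,5-trimethoxyphenyl)-3,7-dioxabicyclo[3.3.0]octan-2-one F1. Excess Et3SiH with BF3·OEt2 (CH2Cl2, −78 °C) should reduce it from the convex face to (1S,5S,6S)-6-(3,4,5-trimethoxyphenyl)-3,7-dioxabicyclo[3.3.0]octan-2-one F2, the lactone being inert to the silane. A second portion of 10 (1.1 equiv, THF, −78 °C, AcOH quench) then adds to the remaining lactone and gives 13. Any 12 formed in the first addition enters step 7, and recovered 8 is reused.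

Step 6. What may go wrong: α-deprotonation of the lactones by the basic aryllithium in place of carbonyl addition, or collapse of a tetrahedral adduct followed by a second addition at the same carbon. The fallback sets out from 8 and comes back at 12; it replaces the lactones by acyl donors that hold a chelated adduct. Me(MeO)NH·HCl with AlMe3 (CH2Cl2, 0 °C to rt) opens both lactones to (2S,3S)-2,3-bis(hydroxymethyl)-N1,N4-dimethoxy-N1,N4-dimethylbutanediamide F3. TBSCl and imidazole (DMF) give its bis(tert-butyldimethylsilyl) ether F4. Reagent 10 (2.3 equiv, THF, −78 °C, AcOH quench) converts both amides into ketones to give (2S,3S)-2,3-bis{[tert-butyl(dimethyl)silyl]oxymethyl}-1,4-bis(3,4,5-trimethoxyphenyl)butane-1,4-dione F5. HF·pyridine (THF, 0 °C) removes the silyl groups and returns 12.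

Step 8. What may go wrong: incomplete epimerisation because the cis isomer is withdrawn from the equilibrium as its bicyclic hemiketal, or base-induced β-elimination of the ring oxygen on long exposure. The fallback sets out from 13 and comes back at 14; it masks the C9 hydroxyl so that no hemiketal can form and a weaker base suffices. TBSCl and imidazole (DMF) give (3,4,5-trimethoxyphenyl)[(2S,3S,4S)-3-{[tert-butyl(dimethyl)silyl]oxymethyl}-2-(3,4,5-trimethoxyphenyl)oxolan-4-yl]methanone F6. Et3N or catalytic DBU (CH2Cl2, rt) should equilibrate it to the (2S,3S,4R) epimer (3,4,5-trimethoxyphenyl)[(2S,3S,4R)-3-{[tert-butyl(dimethyl)silyl]oxymethyl}-2-(3,4,5-trimethoxyphenyl)oxolan-4-yl]methanone F7. HF·pyridine (THF, 0 °C) releases 14.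

Further compounds
F1 | step 7 | (1S,5S)-6-hydroxy-6-(3,4,5-trimethoxyphenyl)-3,7-dioxabicyclo[3.3.0]octan-2-one (anomeric centre undefined) | O=C1OC[C@@H]2[C@H]1COC2(O)c1cc(OC)c(OC)c(OC)c1
F2 | step 7 | (1S,5S,6S)-6-(3,4,5-trimethoxyphenyl)-3,7-dioxabicyclo[3.3.0]octan-2-one (aryl endo) | O=C1OC[C@@H]2[C@H]1CO[C@@H]2c1cc(OC)c(OC)c(OC)c1
F3 | step 6 | (2S,3S)-2,3-bis(hydroxymethyl)-N1,N4-dimethoxy-N1,N4-dimethylbutanediamide | CON(C)C(=O)[C@H](CO)[C@@H](CO)C(=O)N(C)OC
F4 | step 6 | (2S,3S)-2,3-bis{[tert-butyl(dimethyl)silyl]oxymethyl}-N1,N4-dimethoxy-N1,N4-dimethylbutanediamide | CON(C)C(=O)[C@H](CO[Si](C)(C)C(C)(C)C)[C@@H](CO[Si](C)(C)C(C)(C)C)C(=O)N(C)OC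
F5 | step 6 | (2S,3S)-2,3-bis{[tert-butyl(dimethyl)silyl]oxymethyl}-1,4-bis(3,4,5-trimethoxyphenyl)butane-1,4-dione | O=C(c1cc(OC)c(OC)c(OC)c1)[C@H](CO[Si](C)(C)C(C)(C)C)[C@@H](CO[Si](C)(C)C(C)(C)C)C(=O)c1cc(OC)c(OC)c(OC)c1
F6 | step 8 | (3,4,5-trimethoxyphenyl)[(2S,3S,4S)-3-{[tert-butyl(dimethyl)silyl]oxymethyl}-2-(3,4,5-trimethoxyphenyl)oxolan-4-yl]methanone | COc1cc(C(=O)[C@@H]2CO[C@H](c3cc(OC)c(OC)c(OC)c3)[C@@H]2CO[Si](C)(C)C(C)(C)C)cc(OC)c1OC
F7 | step 8 | (3,4,5-trimethoxyphenyl)[(2S,3S,4R)-3-{[tert-butyl(dimethyl)silyl]oxymethyl}-2-(3,4,5-trimethoxyphenyl)oxolan-4-yl]methanone | COc1cc(C(=O)[C@H]2CO[C@H](c3cc(OC)c(OC)c(OC)c3)[C@@H]2CO[Si](C)(C)C(C)(C)C)cc(OC)c1OC
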